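One percent here is one percent of the starting complex charged, with one side product B counting as two, and on that unit the earlier runs can be followed in slow motion.

| flask | starting complex | incoming ligand | remark | time |
|---|---|---|---|---|
| north-east | 0.50 M | 0.75 M | run made earlier |  |
| north | 0.50 M | 1 M | run made earlier |  |
| south-east | 0.50 M | 1.7 M | run made earlier |  |
| noon | 0.50 M | 0.750 M | everything together in a closed stirred flask, run for 25 h | 25 h |
| dusk | 0.50 M | 0.750 M | one stirred flow tank at steady state, fed with the mixture as stated, mean residence time 25 h |  |
| dawn | 0.50 M (fed, over 20.0 h) | 0.750 M | all but starting complex at the start; starting complex goes in evenly over 20.0 h, the run ends at 25 h | 25 h |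
| winter | 0.50 M | 0.750 M (fed, over 20.0 h) | a stirred flask in which incoming ligand is dosed at a steady rate over 20.0 h without added volume, worked up at 25 h | 25 h |

| run | time / h | complex with two exchanged / % | side product A / % |
|---|---|---|---|
| north-east | 1.50 | 10.1 | 4.6 |
| north-east | 5.00 | 28.9 | 18.0 |
| north-east | 8.00 | 38.0 | 20.4 |
| north-east | 15.0 | 50.4 | 21.7 |
| north-east | 20.0 | 54.4 | 20.7 |
| north-east | 25.0 | 57.6 | 21.6 |
| north | 2.50 | 25.4 | 11.3 |
| north | 4.00 | 38.9 | 14.9 |
| north | 6.00 | 48.9 | 15.8 |
| north | 10.0 | 61.0 | 17.6 |
| north | 20.0 | 73.6 | 18.2 |
| north | 30.0 | 77.2 | 17.3 |
| south-east | 2.50 | 49.5 | 9.9 |
| south-east | 4.00 | 66.0 | 10.2 |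
| south-east | 6.00 | 78.3 | 11.1 |
| south-east | 10.0 | 84.8 | 8.8 |
| south-east | 20.0 | 87.7 | 12.5 |
| south-east | 30.0 | 89.1 | 9.7 |

(each reading ± 1 percentage point)

- percent here means starting complex units held: one side product B counts as two
- the stated concentrations are those of everything mixed, before any reaction; amounts are the same in each set-up
- the feed brings no volume worth counting
- the earlier runs were made in a closed, stirred flask

- order of the set-ups by the share of complex with two exchanged in all that became complex with two exchanged or side product A or side product B, at the outlet or at the end, highest first (noon / dusk / dawn / winter)
- share of complex with two exchanged in all that became complex with two exchanged or side product A or side product B, at the outlet or at the end, noon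
- share of complex with two exchanged in all that became complex with two exchanged or side product A or side product B, at the outlet or at the end, dusk
- share of complex with two exchanged in all that became complex with two exchanged or side product A or side product B, at the outlet or at the end, dawn
- share of complex with two exchanged in all that became complex with two exchanged or side product A or side product B, at the outlet or at the end, winter

The share asked for is the selectivity to complex with two exchanged. At the first reading of the north-east run, at 1.50 h, the closed flask shows 10.1% of complex with two exchanged and 4.6% of side product A, so both appear early. In the middle, side product A levels off: it reads 20.4% at 8.00 h and 21.6% at 25.0 h, while complex with two exchanged climbs from 38.0% to 57.6%. At the end of that run, 20.8% of the charge lies in forms we do not read.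

Across the three earlier runs, all at one charge of starting complex, the level read for side product A falls as incoming ligand rises. We take the mean of the last three readings as that level and multiply it by [incoming ligand]/[starting complex] as charged. This gives 32.0% for north-east, 35.4% for north and 35.1% for south-east, although the ligand charge more than doubles across them. Their mean, 34.2%, is our A coefficient: the final side product A per unit of [starting complex]/[incoming ligand] as charged. The runs held [starting complex] at 0.50 M, so its place in the ratio is our assumption.

Noon repeats the north-east recipe. The coefficient gives noon 22.8% of side product A, and with the reading of 57.6% for complex with two exchanged our share for noon is 71.7%, side product B being unread and uncounted. The coefficient comes from closed flasks with the whole charge present from the start, so we reckon no number for dusk, dawn or winter.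

The forecast, holding that “Noon is read directly from the data”, gives dawn > noon > dusk > winter, with 73%, 61%, 74% and 47% for noon, dusk, dawn and winter.

The simulation gives noon > dawn > winter > dusk, with 68.8%, 44.8%, 58.5% and 53.5% for noon, dusk, dawn and winter.

    leaving ligand + starting complex → side product A (k = 0.400 M⁻¹ h⁻¹)
    complex with one exchanged + incoming ligand → leaving ligand + complex with two exchanged (k = 0.420 M⁻¹ h⁻¹)
    starting complex + complex with two exchanged → side product B (k = 0.140 M⁻¹ h⁻¹)
    starting complex + incoming ligand → leaving ligand + complex with one exchanged (k = 0.790 M⁻¹ h⁻¹)

Noon ends with 22.2% of side product A against our 22.8%, and it holds 3.90% of side product B, which our 71.7% left uncounted. The neighbouring flask takes 0.12 M of starting complex, with the other charges and the time as in noon. Its ratio to incoming ligand is 0.160, so the coefficient gives 5.47% of side product A, and that flask holds 5.45%. Its side product B stands at 0.980%, and its share of complex with two exchanged is 93.5%.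

(All runs stem from a simulated flask with made-up constants; the scatter is artificial.)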